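How does the triple product after 6.0 min move as you raise the reagent charge?

| flask | starting material | reagent | remark | time |
|---|---|---|---|---|
| dusk | 2 mM | 1 equiv | run made earlier |  |
| midnight | 2 mM | 6.7 equiv | run made earlier |  |
| eta | 2.0 mM | 1.20 equiv |  | 6.0 min |
| theta | 2.0 mM | 2.50 equiv |  | 6.0 min |
| delta | 2.0 mM | 5.00 equiv |  | 6.0 min |
| zeta | 2.0 mM | 10.0 equiv |  | 6.0 min |

| run | time / min | triple product / % |
|---|---|---|
| dusk | 0.417 | 0 |
| dusk | 1.00 | 0 |
| dusk | 2.00 | 5 |
| dusk | 3.00 | 4 |
| midnight | 0.417 | 22 |
| midnight | 1.00 | 30 |
| midnight | 2.00 | 32 |
| midnight | 3.00 | 26 |

(readings scatter by 2 percentage points)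

- "hardly changes" means that all values lie within two and a half points (for a concentration: within two and a half percent of the largest)

1. amount of triple product at the end, in percent of the starting material charged for eta, theta, delta, zeta, in this order
2. the course of these numbers from the first flask to the last (rises, then falls / rises all the way / falls all the way / falls, then rises / hardly changes)

Freeze what survives a change of charge. Suppose the additions that make the triple product and the one that spends it are both first order in reagent. Then c_reagent cancels from their ratio: it sets how fast the flask runs along one curve, not the curve's height. So, under that supposition, I carry the ceiling, the height that one curve reaches whatever the charge, read from the two top midnight readings as 31.0 %, with a scatter of 2 percentage points on each reading.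

Now my chain. The last two dusk readings average 4.50 %. The product takes 3 additions, so at low charge I scale the yield with the cube of the charge. That gives 7.78 % for eta. For theta the cube gives 70.3 %, more than the ceiling, so I put theta and delta at the ceiling.

I place zeta past the top of the curve. The last two midnight readings give a fall of 0.208 min⁻¹, a reading that carries their scatter. Scaled by charge from 2.00 min onward, that leaves 8.97 %. This is the weak link: it assumes that c_reagent stays in its charged proportion throughout, though each addition takes reagent. Reforged, I keep the midnight rate unscaled and commit to 13.5 %, which is higher.

The forecast differs from this reckoning in its numbers. It gives 5 %, 15 %, 20 % and 8 %, a course that rises, then falls, holding that “That loss should scale with excess reagent”.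

The flasks give 6.62 %, 26.3 %, 28.1 % and 18.4 %: the row rises, then falls.

    starting material + reagent → mono adduct (k = 28.0 M⁻¹ s⁻¹)
    reagent + mono adduct → bis adduct (k = 1.60 M⁻¹ s⁻¹)
    reagent + bis adduct → triple product (k = 39.0 M⁻¹ s⁻¹)
    reagent + triple product → tetra adduct (k = 2.40 M⁻¹ s⁻¹)
    2 reagent → self-condensation product (k = 0.740 M⁻¹ s⁻¹)

The step making bis adduct and the step spending triple product both take reagent, and their constants stand at a ratio of 1.50, a selectivity factor. Against the ceiling of 31.0 %, delta stood at 29.5 % after 3.00 min. In the theta flask, with reagent at 0 %, the triple product after 60.0 min stands at 27.7 %, which is 89.4 % of the ceiling.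

The runs were computed with made-up constants, and the scatter is random.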